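**Retrosynthetic overview**
1. The target quinone comes from two-electron oxidation of 2-methoxy-6-nonadecylhydroquinone.
2. The hydroquinone comes from a new Sc(OTf)3-catalysed quinol-to-hydroquinone 1,2-alkyl shift, which makes the ring–C19 bond next to the carbonyl that is flanked by the methoxy carbon.
3. The p-quinol comes from 1,2-addition of nonadecylmagnesium bromide to the more electrophilic carbonyl of 2-methoxy-1,4-benzoquinone.
4. Ring order: the single six-membered ring is bought intact with the quinone; no ring is formed.

Assumption: the target has no stereocentre, so it is one achiral compound and needs no enantiocontrol; 1-bromononadecane and 2-methoxy-1,4-benzoquinone are taken as catalogue chemicals.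

**Step 1**
Reactants: 1 nonadecyl bromide (1-bromononadecane); 2 methoxy-p-benzoquinone (2-methoxycyclohexa-2,5-diene-1,4-dione)
Product: 5 (±)-4-hydroxy-3-methoxy-4-nonadecylcyclohexa-2,5-dien-1-one, via nonadecylmagnesium bromide 3 (not isolated), via bromomagnesium quinol alkoxide 4 (not isolated)
Conditions: Mg, THF, 45 °C; then add slowly to 2 (1.3 equiv), THF, −78 °C; sat. aq NH4Cl
Reagents that add atoms: none
Why: 1,2-addition of a Grignard reagent to a quinone carbonyl (p-quinol synthesis) goes to the carbonyl next to the methoxy-bearing carbon, because the other carbonyl is a deactivated vinylogous ester and Mg can chelate O1 and the methoxy oxygen; low temperature and inverse addition hold back electron-transfer reduction, and the new carbinol centre forms racemic and is erased in step 2.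

**Step 2**
Reactants: 5 (±)-4-hydroxy-3-methoxy-4-nonadecylcyclohexa-2,5-dien-1-one
Product: 7 hydroquinone 2-methoxy-6-nonadecylbenzene-1,4-diol, via cyclohexa-2,4-dienone keto tautomer 6 (not isolated)
Conditions: Sc(OTf)3 (10 mol %), (CF3)2CHOH–CH2Cl2 1:4, 0.02 M, 0 → 40 °C, Ar
Reagents that add atoms: none
Why: Proposed new method: a Lewis-acid-catalysed vinylogous α-ketol (quinol-to-hydroquinone) 1,2-shift of an unactivated primary alkyl group, used as a regiospecific formal C–H alkylation of a methoxyquinone: Sc(OTf)3 binds the C1 carbonyl of 5, and the C4–alkyl σ bond (parallel to the ring π system, pushed by the C4–OH lone pair) migrates to C5, the β-carbon of the unsubstituted enone arm where the LUMO is concentrated because the methoxy group raises the π* level of the C2=C3 arm; C4 becomes a carbonyl and dienol 6 enolises irreversibly to aromatic 7, so the step is an isomerisation with no co-product that destroys the only stereocentre; the closest known reaction types are the acid-promoted dienone–phenol/p-quinol rearrangement and the vinylogous α-ketol (semipinacol) rearrangement, which to my knowledge have not been shown with a catalytic Lewis acid on a 3-methoxy-p-quinol carrying a simple n-alkyl group.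

**Step 3**
Reactants: 7 hydroquinone 2-methoxy-6-nonadecylbenzene-1,4-diol
Product: 8 target 2-methoxy-6-nonadecyl-1,4-benzoquinone (2-methoxy-6-nonadecylcyclohexa-2,5-diene-1,4-dione)
Conditions: Ag2O (2.5 equiv), Et2O, rt, dark
Reagents that add atoms: none
Why: Ag2O dehydrogenation of an electron-rich hydroquinone to its p-quinone is a fast, clean two-electron oxidation that leaves the enol ether and the alkyl chain untouched; no stereocentre is involved.

**Compound list**
1 | 1-bromononadecane | CCCCCCCCCCCCCCCCCCCBr | starting material
2 | 2-methoxy-1,4-benzoquinone (2-methoxycyclohexa-2,5-diene-1,4-dione) | COC1=CC(=O)C=CC1=O | starting material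
3 | nonadecylmagnesium bromide | CCCCCCCCCCCCCCCCCCC[Mg]Br | intermediate
4 | bromomagnesium 2-methoxy-1-nonadecyl-4-oxocyclohexa-2,5-dien-1-olate (racemic; magnesium alkoxide of 5) | CCCCCCCCCCCCCCCCCCCC1(O[Mg]Br)C=CC(=O)C=C1OC | intermediate
5 | 4-hydroxy-3-methoxy-4-nonadecylcyclohexa-2,5-dien-1-one (racemic p-quinol; C4 centre uncontrolled and lost in step 2) | CCCCCCCCCCCCCCCCCCCC1(O)C=CC(=O)C=C1OC | intermediate
6 | 4-hydroxy-2-methoxy-6-nonadecylcyclohexa-2,4-dien-1-one (racemic keto tautomer of 7) | CCCCCCCCCCCCCCCCCCCC1C=C(O)C=C(OC)C1=O | intermediate
7 | 2-methoxy-6-nonadecylbenzene-1,4-diol | CCCCCCCCCCCCCCCCCCCc1cc(O)cc(OC)c1O | intermediate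
8 | 2-methoxy-6-nonadecyl-1,4-benzoquinone (achiral) | CCCCCCCCCCCCCCCCCCCC1=CC(=O)C=C(OC)C1=O | target

**Totals**
Total step count: 3. Longest linear sequence: 3.

**Steps most likely to fail**

Step 2 (the proposed new shift) is the most uncertain. The methoxy group stabilises the Sc-bound dienone, so the shift may be slow. A competing shift to the methoxy-bearing C3, followed by loss of methanol, would give nonadecyl-1,4-benzoquinone, and intermolecular conjugate addition could give oligomers. The fallback uses known chemistry, sets out from 1 and comes back at 8. Bromide 1 is converted into its Grignard reagent 3 as in step 1 and cross-coupled with commercial 1-bromo-3,5-dimethoxybenzene (COc1cc(Br)cc(OC)c1) under Kumada conditions (NiCl2(dppp) 2 mol %, THF, reflux) to give 1,3-dimethoxy-5-nonadecylbenzene F1. Mono-demethylation with NaSEt in DMF at 150 °C and work-up with aq HCl gives 3-methoxy-5-nonadecylphenol F2. Teuber oxidation with (KSO3)2NO (Fremy's salt, 2.2 equiv, KH2PO4 buffer, CH2Cl2–H2O, Aliquat 336) puts the second oxygen para to the hydroxyl, between the methoxy and the alkyl group, and gives 8 directly, so 5, 6 and 7 are by-passed.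

Step 1 is the next risk. The quinone can be reduced by electron transfer to methoxyhydroquinone, and conjugate addition or attack at the other carbonyl can lower the yield of 5. The fallback sets out from 1 and comes back at 5. Commercial 2,4-dimethoxyphenol (COc1ccc(O)c(OC)c1) is oxidised with PhI(OAc)2 in MeOH at 0 °C to the quinone monoketal 2,4,4-trimethoxycyclohexa-2,5-dien-1-one F3, in which the only free carbonyl is the one to be attacked and the quinone oxidising power is masked. Grignard reagent 3, made from 1, adds to it in THF at −78 °C and gives, after NH4Cl work-up, (±)-1-nonadecyl-2,4,4-trimethoxycyclohexa-2,5-dien-1-ol F4. Brief treatment with 5% aq AcOH in THF hydrolyses the ketal and returns 5.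

Step 3 is the least risky, but free 7 is air-sensitive and can give quinhydrone-type mixtures that are hard to purify before oxidation. The fallback sets out from 7 and comes back at 8. Crude 7 is O-methylated (MeI, K2CO3, acetone, reflux, Ar) to the air-stable 1,2,5-trimethoxy-3-nonadecylbenzene F5, which is chromatographed. Oxidative demethylation with (NH4)2Ce(NO3)6 in MeCN–H2O at 0 °C then removes the two para-related methyl groups and gives 8.

**Further compounds**
F1 | step 2 | 1,3-dimethoxy-5-nonadecylbenzene | CCCCCCCCCCCCCCCCCCCc1cc(OC)cc(OC)c1
F2 | step 2 | 3-methoxy-5-nonadecylphenol | CCCCCCCCCCCCCCCCCCCc1cc(O)cc(OC)c1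
F3 | step 1 | 2,4,4-trimethoxycyclohexa-2,5-dien-1-one | COC1=CC(OC)(OC)C=CC1=O
F4 | step 1 | 1-nonadecyl-2,4,4-trimethoxycyclohexa-2,5-dien-1-ol (racemic) | CCCCCCCCCCCCCCCCCCCC1(O)C=CC(OC)(OC)C=C1OC
F5 | step 3 | 1,2,5-trimethoxy-3-nonadecylbenzene | CCCCCCCCCCCCCCCCCCCc1cc(OC)cc(OC)c1OC
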